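**Retrosynthetic overview**
1. Ring lettering: a = lactone O–CH, b = ring-fusion CH, c = CH2, d = CHOH, e = CHMe, f = acyl carbinol carbon, g = ester O–CH. The target is the cycloheptane a–g, cis-fused at a/b to an α-methylene-γ-lactone.
2. Feature used: C-a and C-d are oxygen-bearing ring carbons in a 1,4 relation, joined on one side by the oxygenated three-carbon run C-g(O)–C-f(O)–C-e(Me). Cutting C-a–C-g and C-d–C-e gives furan (C-a to C-d plus the C-a oxygen) and a 1-alkoxy-3-methyl-2-oxyallyl cation (C-g, C-f, C-e).
3. Ring order: the cycloheptene and its oxygen bridge form together in the (4+3) cycloaddition. The bridge is then opened at C-d by syn SN2′ delivery of a 2-propenyl group to C-b. The lactone ring is closed last, by oxidising that group onto the C-a hydroxyl.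
4. Later disconnections: the C-d oxygen and the C-e configuration are re-set through the C-f enone (epoxidation, reductive opening, equilibration). The C-f–acyl bond comes from acetylide addition to the C-f ketone and CO2-mediated alkyne hydration. The C-g ester is installed after cleavage of the 1-phenylethyl auxiliary.

Key step: step 5

Convention: α is the ring face that carries the C-a oxygen, β the opposite face.
Assumption: the (S)-1-phenylethyl group is taken to shield the cation face that leads to the (1R,2S,4R,5S) adduct 8; if the sense of induction is the opposite, (R)-1-phenylethanol is used in step 3 and nothing else changes.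

**Route**

Step 1
Reactants: 1 methyl 2,2-dimethoxyacetate
Product: 2 N-methoxy-N-methyl-2,2-dimethoxyacetamide
Conditions: MeNH(OMe)·HCl, i-PrMgCl, THF, −20 °C
Reagents that add atoms: N,O-dimethylhydroxylamine hydrochloride (SMILES CNOC.Cl)
Why: Aminolysis of the non-enolisable ester by the chloromagnesium amide (N-methoxy-N-methyl amide formation) is reliable and creates no stereocentre.

Step 2
Reactants: 2 N-methoxy-N-methyl-2,2-dimethoxyacetamide
Product: 3 1,1-dimethoxybutan-2-one
Conditions: EtMgBr, THF, 0 °C; aq. NH4Cl
Reagents that add atoms: ethylmagnesium bromide (SMILES CC[Mg]Br)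
Why: Weinreb ketone synthesis: the magnesium chelate of the tetrahedral adduct survives until work-up, so addition should stop at the ethyl ketone.

Step 3
Reactants: 3 1,1-dimethoxybutan-2-one; 4 (S)-1-phenylethanol
Product: 5 1-methoxy-1-[(S)-1-phenylethoxy]butan-2-one (both acetal epimers)
Conditions: TsOH·H2O (cat.), neat, 45 °C, reduced pressure (MeOH removed)
Reagents that add atoms: none
Why: Acid-catalysed transacetalisation driven by removal of methanol exchanges one methoxy group; the new acetal centre forms as both epimers, which is immaterial because it becomes planar in step 5.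

Step 4
Reactants: 5 1-methoxy-1-[(S)-1-phenylethoxy]butan-2-one
Product: 6 (Z)-1-methoxy-1-[(S)-1-phenylethoxy]-2-(triethylsilyloxy)but-2-ene (both acetal epimers)
Conditions: LiN(i-Pr)2, THF–DMPU, −78 °C; Et3SiCl
Reagents that add atoms: chlorotriethylsilane (SMILES CC[Si](CC)(CC)Cl)
Why: Silyl enol ether formation by kinetic deprotonation at the CH2 group (the acetal C–H is hindered and would give a doubly oxygenated enolate); the dipolar cosolvent should favour the Z enolate, which places the methyl group in a W position of the later cation.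

Step 5
Reactants: 6 (Z)-1-methoxy-1-[(S)-1-phenylethoxy]-2-(triethylsilyloxy)but-2-ene; 7 furan
Product: 8 (1R,2S,4R,5S)-4-methyl-2-[(1S)-1-phenylethoxy]-8-oxabicyclo[3.2.1]oct-6-en-3-one
Conditions: Me3SiOTf (0.1 equiv), furan (5 equiv), CH2Cl2, −95 °C; Et3N quench
Reagents that add atoms: none
Why: Me3SiOTf removes the methoxy group of the mixed acetal to give a 1-(1-phenylethoxy)-3-methyl-2-(triethylsiloxy)allyl cation whose Z enol ether geometry puts both terminal substituents in W positions, and furan bonds through its two α-carbons to the two allyl termini in a concerted or rapidly stepwise (4+3) cycloaddition, after which silyl transfer to triflate releases the ketone and a silyl triflate that carries the chain. The closest known reaction type is the silyl triflate-promoted (4+3) cycloaddition of furan with siloxyallyl cations generated from α-keto acetal silyl enol ethers, including mixed acetals of 1-phenylethanol. The cycloheptenone ring closes by intermolecular union of a four-carbon and a three-carbon component through the C-a–C-g and C-d–C-e bonds, and the same two bonds close the bridging tetrahydropyran-4-one ring that contains the furan oxygen. C-a and C-d are set cis by suprafacial addition across furan, C-g and C-e are set equatorial (trans to the oxygen bridge) by the W cation reacting through the compact transition state, and the absolute sense of all four centres follows from the (S)-1-phenylethyl group shielding one face of the cation. The step needs ionisation of the methoxy rather than the 1-phenylethoxy group, which the less hindered methoxy oxygen should secure by being silylated first, and high facial selectivity, for which the auxiliary sits directly on the cationic oxygen and the reaction is run at −95 °C.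

Step 6
Reactants: 8 (1R,2S,4R,5S)-4-methyl-2-[(1S)-1-phenylethoxy]-8-oxabicyclo[3.2.1]oct-6-en-3-one
Product: 9 axial C-f alcohol of the oxabicycle (hydroxyl cis to the equatorial ether and methyl groups)
Conditions: LiBH(s-Bu)3, THF, −78 °C
Reagents that add atoms: none
Why: Bulky borohydride reduction: hydride approaches C-f from the open equatorial direction, away from the two-carbon alkene bridge, so the axial alcohol should form; this temporary centre masks the ketone for step 8.

Step 7
Reactants: 9 axial C-f alcohol of the oxabicycle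
Product: 10 C-f triethylsilyl ether of the oxabicycle
Conditions: Et3SiOTf, 2,6-lutidine, CH2Cl2, 0 °C
Reagents that add atoms: triethylsilyl triflate (SMILES CC[Si](CC)(CC)OS(=O)(=O)C(F)(F)F)
Why: Silylation of the hindered axial alcohol with the silyl triflate gives an ether that tolerates the organolithium of step 8 and can later be removed beside a tert-butyldimethylsilyl ether.

Step 8
Reactants: 10 C-f triethylsilyl ether of the oxabicycle
Product: 11 ring-opened cyclohept-3-en-1-ol (C-a OH α; C-b 2-propenyl α; C-c=C-d alkene)
Conditions: 2-bromopropene, t-BuLi (2 equiv), Et2O, −78 °C; then 10, TMEDA, Et2O, 0 °C → rt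
Reagents that add atoms: 2-propenyllithium (SMILES [Li]C(C)=C)
Why: Organolithium SN2′ ring opening of an oxabicyclic alkene: lithium bound to the bridging oxygen delivers the alkenyl group to the exo face of C-b, which sets C-b cis to the C-a oxygen, and attack at C-b rather than C-c is expected because ionisation of the C-a–O bond is retarded by the adjacent C-g ether.

Step 9
Reactants: 11 ring-opened cyclohept-3-en-1-ol
Product: 12 C-a tert-butyldimethylsilyl ether
Conditions: t-BuMe2SiOTf, 2,6-lutidine, CH2Cl2, 0 °C
Reagents that add atoms: tert-butyldimethylsilyl triflate (SMILES CC(C)(C)[Si](C)(C)OS(=O)(=O)C(F)(F)F)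
Why: Silylation of the C-a hydroxyl, so that only the C-f oxygen is oxidised in step 11.

Step 10
Reactants: 12 C-a tert-butyldimethylsilyl ether
Product: 13 C-f alcohol (C-f OH β; C-a silyl ether kept)
Conditions: PPTS, MeOH–CH2Cl2, 0 °C
Reagents that add atoms: none
Why: Acid-catalysed methanolysis removes a triethylsilyl ether far faster than a tert-butyldimethylsilyl ether, so only the C-f hydroxyl should be freed.

Step 11
Reactants: 13 C-f alcohol
Product: 15 conjugated enone (C-f ketone; C-e=C-d alkene), via β,γ-unsaturated ketone 14 (not isolated)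
Conditions: Dess–Martin periodinane, CH2Cl2, 0 °C → rt; aq. work-up; crude ketone, DBU (0.2 equiv), CH2Cl2, rt
Reagents that add atoms: none
Why: Dess–Martin oxidation followed by base-catalysed isomerisation through the dienolate to the conjugated trisubstituted enone; the C-e centre (wrong for the target) and the temporary C-f centre are erased on purpose.

Step 12
Reactants: 15 conjugated enone
Product: 16 β-epoxy ketone (C-d and C-e oxygen β; C-e methyl α)
Conditions: 30% H2O2, NaOH (cat.), MeOH, 0 °C
Reagents that add atoms: hydrogen peroxide (SMILES OO)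
Why: Weitz–Scheffer epoxidation: hydroperoxide should add to C-d on the β-face, anti to the C-b 2-propenyl group as in 5-substituted 2-methylcyclohex-2-enones, which sets the C-d oxygen trans to the C-a oxygen.

Step 13
Reactants: 16 β-epoxy ketone
Product: 17 β-hydroxy ketone (C-d OH β; both C-e epimers)
Conditions: SmI2, THF–MeOH, −90 °C
Reagents that add atoms: none
Why: Samarium diiodide reduction of an α,β-epoxy ketone cleaves the C-e–O bond through the ketyl and leaves C-d untouched; C-e forms unselectively on protonation of the samarium enolate and is settled in step 14.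

Step 14
Reactants: 17 β-hydroxy ketone
Product: 19 C-d silyl ether with C-e methyl α, via silyl ether epimer mixture 18 (not isolated)
Conditions: t-BuMe2SiOTf, 2,6-lutidine, CH2Cl2, −78 °C; aq. work-up; crude, DBU (0.3 equiv), toluene, rt
Reagents that add atoms: tert-butyldimethylsilyl triflate (SMILES CC(C)(C)[Si](C)(C)OS(=O)(=O)C(F)(F)F)
Why: Silyl ether formation and then base-catalysed epimerisation α to the ketone: enolisation toward C-e should funnel both epimers into the thermodynamically preferred one, with the methyl α and trans to both the C-d silyloxy and C-g ether groups, which sets C-e.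

Step 15
Reactants: 20 (S)-but-3-yn-2-ol
Product: 21 (S)-tert-butyl(but-3-yn-2-yloxy)dimethylsilane
Conditions: t-BuMe2SiCl, imidazole, CH2Cl2, rt
Reagents that add atoms: tert-butyldimethylsilyl chloride (SMILES CC(C)(C)[Si](C)(C)Cl)
Why: Standard silylation of the propargylic alcohol; the purchased stereocentre is not involved.

Step 16
Reactants: 19 C-d silyl ether ketone; 21 (S)-tert-butyl(but-3-yn-2-yloxy)dimethylsilane
Product: 24 tertiary propargylic alcohol (C-f OH α; alkynyl β), via lithium acetylide 22 (not isolated), via dichlorocerium acetylide 23 (not isolated)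
Conditions: 21, n-BuLi, THF, −78 °C; CeCl3, −78 °C; then 19, −78 → −40 °C
Reagents that add atoms: none
Why: 1,2-Addition of an alkynylcerium dichloride, whose low basicity should suppress enolisation and β-elimination; with CeCl3 chelating the carbonyl and C-g ether oxygens the ether stays in the carbonyl plane and the slim acetylide should enter on the β-face anti to the C-e methyl group, which sets C-f with the hydroxyl α and the carbon chain β.

Step 17
Reactants: 24 tertiary propargylic alcohol
Product: 26 α-hydroxy ketone with the (S)-3-silyloxybutanoyl chain on C-f, via alkylidene cyclic carbonate 25 (not isolated)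
Conditions: AgOAc (10 mol%), DBU, CO2 (1 atm), MeCN, rt; then H2O, 40 °C
Reagents that add atoms: water (SMILES O)
Why: Silver-catalysed carboxylative cyclisation of a tertiary propargylic alcohol: the carbonate formed from the alkoxide and CO2 adds 5-exo-dig to the activated alkyne at the carbon next to C-f, and hydrolysis of the Z-alkylidene carbonate with loss of CO2 places the ketone at exactly that carbon.

Step 18
Reactants: 26 α-hydroxy ketone
Product: 27 C-g alcohol (C-g OH β; C-f OH α)
Conditions: BCl3·SMe2, CH2Cl2, −20 °C; MeOH quench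
Reagents that add atoms: none
Why: Lewis acid cleavage of the secondary benzylic ether by ionisation at the benzylic carbon, so the C-g–O bond and configuration are retained; the three secondary silyl ethers and the alkene should survive at low temperature.

Step 19
Reactants: 27 C-g alcohol; 28 (R)-2-methylbutanoic acid
Product: 29 C-g (R)-2-methylbutanoate
Conditions: DCC, DMAP (cat.), CH2Cl2, 0 °C → rt
Reagents that add atoms: none
Why: Steglich esterification: the C-g hydroxyl is the only acylable alcohol (the C-f hydroxyl is tertiary, the others are silylated), and carbodiimide coupling at 0 °C should not epimerise the α-centre of the acid.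

Step 20
Reactants: 29 C-g (R)-2-methylbutanoate
Product: 30 allylic alcohol (C-b 3-hydroxyprop-1-en-2-yl α)
Conditions: SeO2 (0.3 equiv), t-BuOOH, CH2Cl2, rt
Reagents that add atoms: tert-butyl hydroperoxide (SMILES CC(C)(C)OO), its oxygen transferred through selenium dioxide (SMILES O=[Se]=O)
Why: Selenium dioxide-catalysed allylic oxidation (ene reaction then 2,3-sigmatropic shift) of the 1,1-disubstituted alkene, which should oxidise the methyl group in preference to the ring methine and leave the ketone and the tertiary alcohol alone.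

Step 21
Reactants: 30 allylic alcohol
Product: 31 desilylated pentaol
Conditions: HF·pyridine, THF–pyridine, 0 °C → rt
Reagents that add atoms: none
Why: Fluoride-mediated cleavage of the three silyl ethers under buffered acidic conditions, which the ester, the ketone and the tertiary alcohol should tolerate without acyl migration.

Step 22
Reactants: 31 desilylated pentaol
Product: 32 CNP0291806.3
Conditions: MnO2 (activated, excess), CH2Cl2, rt
Reagents that add atoms: none
Why: Oxidative lactonisation: manganese dioxide oxidises only the allylic primary alcohol, the enal is trapped by the cis C-a hydroxyl as a five-membered allylic lactol, and this is oxidised on to the α-methylene-γ-lactone, closing the last ring with the cis fusion fixed in step 8.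

**Compound list**
1 | methyl 2,2-dimethoxyacetate | COC(OC)C(=O)OC | starting material
2 | N-methoxy-N-methyl-2,2-dimethoxyacetamide | COC(OC)C(=O)N(C)OC | intermediate
3 | 1,1-dimethoxybutan-2-one | CCC(=O)C(OC)OC | intermediate
4 | (S)-1-phenylethanol | C[C@H](O)c1ccccc1 | starting material
5 | 1-methoxy-1-[(S)-1-phenylethoxy]butan-2-one (both epimers at the acetal carbon) | CCC(=O)C(OC)O[C@@H](C)c1ccccc1 | intermediate
6 | (Z)-1-methoxy-1-[(S)-1-phenylethoxy]-2-(triethylsilyloxy)but-2-ene (both epimers at the acetal carbon) | C/C=C(\O[Si](CC)(CC)CC)C(OC)O[C@@H](C)c1ccccc1 | intermediate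
7 | furan | c1ccoc1 | starting material
8 | (1R,2S,4R,5S)-4-methyl-2-[(1S)-1-phenylethoxy]-8-oxabicyclo[3.2.1]oct-6-en-3-one (ether and methyl equatorial) | O1[C@@H]2C=C[C@H]1[C@@H](C)C(=O)[C@H]2O[C@@H](C)c3ccccc3 | intermediate
9 | 4-methyl-2-[(S)-1-phenylethoxy]-8-oxabicyclo[3.2.1]oct-6-en-3-ol; skeleton as in 8; hydroxyl axial and cis to the ether and methyl groups | O1[C@@H]2C=C[C@H]1[C@@H](C)[C@@H](O)[C@H]2O[C@@H](C)c3ccccc3 | intermediate
10 | triethylsilyl ether of 9 | O1[C@@H]2C=C[C@H]1[C@@H](C)[C@@H](O[Si](CC)(CC)CC)[C@H]2O[C@@H](C)c3ccccc3 | intermediate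
11 | 5-methyl-7-[(S)-1-phenylethoxy]-2-(prop-1-en-2-yl)-6-(triethylsilyloxy)cyclohept-3-en-1-ol; C-a OH α; C-b 2-propenyl α; C-e methyl β; C-f silyloxy β; C-g ether β | O[C@@H]1[C@H](C(C)=C)C=C[C@@H](C)[C@@H](O[Si](CC)(CC)CC)[C@H]1O[C@@H](C)c1ccccc1 | intermediate
12 | C-a tert-butyldimethylsilyl ether of 11 | CC(C)(C)[Si](C)(C)O[C@@H]1[C@H](C(C)=C)C=C[C@@H](C)[C@@H](O[Si](CC)(CC)CC)[C@H]1O[C@@H](C)c1ccccc1 | intermediate
13 | 12 without the triethylsilyl group (C-f OH β) | CC(C)(C)[Si](C)(C)O[C@@H]1[C@H](C(C)=C)C=C[C@@H](C)[C@@H](O)[C@H]1O[C@@H](C)c1ccccc1 | intermediate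
14 | β,γ-unsaturated ketone: C-f ketone; C-c=C-d alkene; C-e methyl β | CC(C)(C)[Si](C)(C)O[C@@H]1[C@H](C(C)=C)C=C[C@@H](C)C(=O)[C@H]1O[C@@H](C)c1ccccc1 | intermediate (not isolated)
15 | 6-(tert-butyldimethylsilyloxy)-2-methyl-7-[(S)-1-phenylethoxy]-5-(prop-1-en-2-yl)cyclohept-2-en-1-one; C-a silyloxy α; C-b 2-propenyl α; C-g ether β | CC(C)(C)[Si](C)(C)O[C@@H]1[C@H](C(C)=C)CC=C(C)C(=O)[C@H]1O[C@@H](C)c1ccccc1 | intermediate
16 | 2,3-epoxide of 15 on the β-face (C-d and C-e oxygen β; C-e methyl α) | CC(C)(C)[Si](C)(C)O[C@@H]1[C@H](C(C)=C)C[C@H]2O[C@@]2(C)C(=O)[C@H]1O[C@@H](C)c1ccccc1 | intermediate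
17 | β-hydroxy ketone: C-d OH β; C-e methyl as both epimers | CC(C)(C)[Si](C)(C)O[C@@H]1[C@H](C(C)=C)C[C@@H](O)C(C)C(=O)[C@H]1O[C@@H](C)c1ccccc1 | intermediate
18 | C-d tert-butyldimethylsilyl ether of 17 (both C-e epimers) | CC(C)(C)[Si](C)(C)O[C@@H]1[C@H](C(C)=C)C[C@@H](O[Si](C)(C)C(C)(C)C)C(C)C(=O)[C@H]1O[C@@H](C)c1ccccc1 | intermediate (not isolated)
19 | cycloheptanone: C-a OSi(t-Bu)Me2 α; C-b 2-propenyl α; C-d OSi(t-Bu)Me2 β; C-e methyl α; C-f ketone; C-g O-(S)-1-phenylethyl β | CC(C)(C)[Si](C)(C)O[C@@H]1[C@H](C(C)=C)C[C@@H](O[Si](C)(C)C(C)(C)C)[C@H](C)C(=O)[C@H]1O[C@@H](C)c1ccccc1 | intermediate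
20 | (S)-but-3-yn-2-ol | C#C[C@H](C)O | starting material
21 | (S)-tert-butyl(but-3-yn-2-yloxy)dimethylsilane | C#C[C@H](C)O[Si](C)(C)C(C)(C)C | intermediate
22 | lithium acetylide of 21 | [Li]C#C[C@H](C)O[Si](C)(C)C(C)(C)C | intermediate (not isolated)
23 | dichlorocerium acetylide of 21 | Cl[Ce](Cl)C#C[C@H](C)O[Si](C)(C)C(C)(C)C | intermediate (not isolated)
24 | tertiary propargylic alcohol: 19 with C-f OH α and C-f β-[(S)-3-(tert-butyldimethylsilyloxy)but-1-ynyl] | CC(C)(C)[Si](C)(C)O[C@@H]1[C@H](C(C)=C)C[C@@H](O[Si](C)(C)C(C)(C)C)[C@H](C)[C@@](O)(C#C[C@H](C)O[Si](C)(C)C(C)(C)C)[C@H]1O[C@@H](C)c1ccccc1 | intermediate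
25 | spiro (Z)-alkylidene 1,3-dioxolan-2-one on C-f (ring oxygen α on C-f) | CC(C)(C)[Si](C)(C)O[C@@H]1[C@H](C(C)=C)C[C@@H](O[Si](C)(C)C(C)(C)C)[C@H](C)[C@]2(OC(=O)O/C2=C\[C@H](C)O[Si](C)(C)C(C)(C)C)[C@H]1O[C@@H](C)c1ccccc1 | intermediate (not isolated)
26 | α-hydroxy ketone: C-f OH α; C-f β-[(S)-3-(tert-butyldimethylsilyloxy)butanoyl]; C-g O-(S)-1-phenylethyl β | CC(C)(C)[Si](C)(C)O[C@@H]1[C@H](C(C)=C)C[C@@H](O[Si](C)(C)C(C)(C)C)[C@H](C)[C@@](O)(C(=O)C[C@H](C)O[Si](C)(C)C(C)(C)C)[C@H]1O[C@@H](C)c1ccccc1 | intermediate
27 | 26 without the 1-phenylethyl group (C-g OH β) | CC(C)(C)[Si](C)(C)O[C@@H]1[C@H](C(C)=C)C[C@@H](O[Si](C)(C)C(C)(C)C)[C@H](C)[C@@](O)(C(=O)C[C@H](C)O[Si](C)(C)C(C)(C)C)[C@H]1O | intermediate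
28 | (R)-2-methylbutanoic acid | CC[C@@H](C)C(=O)O | starting material
29 | C-g (R)-2-methylbutanoate of 27 | CC(C)(C)[Si](C)(C)O[C@@H]1[C@H](C(C)=C)C[C@@H](O[Si](C)(C)C(C)(C)C)[C@H](C)[C@@](O)(C(=O)C[C@H](C)O[Si](C)(C)C(C)(C)C)[C@H]1OC(=O)[C@H](C)CC | intermediate
30 | 29 with the C-b substituent oxidised to 3-hydroxyprop-1-en-2-yl | CC(C)(C)[Si](C)(C)O[C@@H]1[C@H](C(CO)=C)C[C@@H](O[Si](C)(C)C(C)(C)C)[C@H](C)[C@@](O)(C(=O)C[C@H](C)O[Si](C)(C)C(C)(C)C)[C@H]1OC(=O)[C@H](C)CC | intermediate
31 | desilylated pentaol: C-a OH α; C-b 3-hydroxyprop-1-en-2-yl α; C-d OH β; C-e methyl α; C-f OH α and β-[(S)-3-hydroxybutanoyl]; C-g β-(R)-2-methylbutanoate | O[C@@H]1[C@H](C(CO)=C)C[C@@H](O)[C@H](C)[C@@](O)(C(=O)C[C@H](C)O)[C@H]1OC(=O)[C@H](C)CC | intermediate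
32 | CNP0291806.3: cis-fused α-methylene-γ-lactone (C-a O α; C-b C α); C-d OH β; C-e methyl α; C-f OH α and β-[(S)-3-hydroxybutanoyl]; C-g β-(R)-2-methylbutanoate | C=C1C(=O)O[C@@H]2[C@H]1C[C@@H](O)[C@H](C)[C@@](O)(C(=O)C[C@H](C)O)[C@H]2OC(=O)[C@H](C)CC | target

**Step count**
Total: 22 steps. Longest linear sequence: 21 steps (steps 1–14 and 16–22; step 15 is the side branch).

**Steps most likely to fail**

Step 8. Transfer of the sp2 lithium reagent to the only moderately strained alkene may be slow, so that deprotonation next to the benzylic ether, or attack at C-c with cleavage of the C-a–O bond, competes. The fallback sets out from 10 and comes back at 11. It replaces the anionic SN2′ displacement by a catalytic syn carbometalation and β-oxygen elimination: 2-propenylboronic acid pinacol ester, PdCl2(dppp) (divalent palladium, 5 mol%), Cs2CO3, MeOH, 60 °C. The alkenylpalladium species should add to the exo face and the resulting palladium alkyl should expel the bridging oxygen as an alkoxide, giving the same alcohol 11. No new compound is made on the way (F0).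

Step 16. The acetylide may approach the α-face instead (anti to the C-g ether if chelation fails), giving the C-f epimer, or the ketone may enolise with loss of a β-silyloxy group. The fallback sets out from 19 and comes back at 26. It reverses the order of C–C and C–O bond formation at C-f, so that a reagent preference for the α-face delivers the oxygen and not the carbon. Wittig methoxymethylenation of 19 (Ph3P=CHOMe from the phosphonium chloride and KN(SiMe3)2, THF) should give the exocyclic enol ether F1. Dimethyldioxirane in acetone at −78 °C and aqueous work-up should oxidise only this electron-rich alkene, anti to the C-g ether, to the α-hydroxy aldehyde F2. The silylated sulfone F3, made from (S)-1-(phenylsulfonyl)propan-2-ol with t-BuMe2SiCl and imidazole, is lithiated (n-BuLi, THF, −78 °C, excess) and added to F2 to give the β-hydroxy sulfone F4. Dess–Martin oxidation should give the β-keto sulfone F5, and desulfonylation with Al(Hg) in THF–H2O returns 26.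

Step 14. Equilibration at C-e may be incomplete, or the enolate may expel the C-d or C-a silyloxy group (E1cB) during the DBU treatment. The fallback sets out from 15 and comes back at 19. It brings in the C-d oxygen as a boron substituent, next to which C-e can be equilibrated without an eliminable group. Copper-catalysed conjugate borylation of 15 (CuCl, NaOt-Bu, Xantphos, B2pin2, MeOH, THF), anti to the C-b substituent, followed by DBU equilibration should give the β-boryl ketone F6 with the methyl trans to the boronate. Oxidation with NaBO3·4H2O in THF–H2O, with retention at carbon, should give the single β-hydroxy ketone epimer F7, and silylation (t-BuMe2SiOTf, 2,6-lutidine) returns 19.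

**Further compounds**
F0 | step 8 | none | none
F1 | step 16 | exocyclic methoxymethylene enol ether of 19 (E/Z mixture) | CC(C)(C)[Si](C)(C)O[C@@H]1[C@H](C(C)=C)C[C@@H](O[Si](C)(C)C(C)(C)C)[C@H](C)C(=COC)[C@H]1O[C@@H](C)c1ccccc1
F2 | step 16 | α-hydroxy aldehyde (C-f OH α; formyl β) | CC(C)(C)[Si](C)(C)O[C@@H]1[C@H](C(C)=C)C[C@@H](O[Si](C)(C)C(C)(C)C)[C@H](C)[C@@](O)(C=O)[C@H]1O[C@@H](C)c1ccccc1
F3 | step 16 | (S)-tert-butyldimethyl{[1-(phenylsulfonyl)propan-2-yl]oxy}silane | C[C@@H](CS(=O)(=O)c1ccccc1)O[Si](C)(C)C(C)(C)C
F4 | step 16 | β-hydroxy sulfone adduct of F2 and F3 (epimers at the two new side-chain centres) | CC(C)(C)[Si](C)(C)O[C@@H]1[C@H](C(C)=C)C[C@@H](O[Si](C)(C)C(C)(C)C)[C@H](C)[C@@](O)(C(O)C([C@H](C)O[Si](C)(C)C(C)(C)C)S(=O)(=O)c2ccccc2)[C@H]1O[C@@H](C)c1ccccc1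
F5 | step 16 | β-keto sulfone (epimers at the sulfonyl carbon) | CC(C)(C)[Si](C)(C)O[C@@H]1[C@H](C(C)=C)C[C@@H](O[Si](C)(C)C(C)(C)C)[C@H](C)[C@@](O)(C(=O)C([C@H](C)O[Si](C)(C)C(C)(C)C)S(=O)(=O)c2ccccc2)[C@H]1O[C@@H](C)c1ccccc1
F6 | step 14 | β-boryl ketone (C-d pinacolboronate β; C-e methyl α) | CC(C)(C)[Si](C)(C)O[C@@H]1[C@H](C(C)=C)C[C@@H](B2OC(C)(C)C(C)(C)O2)[C@H](C)C(=O)[C@H]1O[C@@H](C)c1ccccc1
F7 | step 14 | β-hydroxy ketone as one epimer (C-d OH β; C-e methyl α) | CC(C)(C)[Si](C)(C)O[C@@H]1[C@H](C(C)=C)C[C@@H](O)[C@H](C)C(=O)[C@H]1O[C@@H](C)c1ccccc1
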